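1. Per cent of the starting material charged is the unit of every reading here, and target and side product are read in it side by side.

| flask | starting material | coupling partner | protic impurity | temperature | remark | time |
|---|---|---|---|---|---|---|
| Monday's | 0.12 M | 1 M | 10 mM | 20 °C | run made earlier |  |
| Wednesday's | 0.34 M | 1 M | 10 mM | 35 °C | run made earlier |  |
| green | 0.15 M | 1.00 M | 10.0 mM | 35 °C |  | 5.0 min |
| grey | 0.50 M | 1.00 M | 10.0 mM | 35 °C |  | 10 min |

| run | time / min | target / % | side product / % |
|---|---|---|---|
| Monday's | 1.00 | 4 | 1 |
| Monday's | 3.00 | 10 | 1 |
| Monday's | 5.00 | 17 | 6 |
| Monday's | 8.00 | 25 | 14 |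
| Monday's | 10.0 | 31 | 15 |
| Monday's | 15.0 | 40 | 17 |
| Wednesday's | 1.33 | 20 | 10 |
| Wednesday's | 2.50 | 30 | 14 |
| Wednesday's | 4.00 | 38 | 18 |
| Wednesday's | 5.00 | 46 | 23 |
| Wednesday's | 6.00 | 48 | 22 |
| Wednesday's | 8.00 | 54 | 26 |

(each reading ± 1.5 percentage points)

- the flask that ends with the higher share of target in all that became target or side product, or "neither" when 2 percentage points or less lies between them (green / grey / neither)
- share of target in all that became target or side product, green
- share of target in all that became target or side product, grey

- steps that have been proposed: starting material + coupling partner <-> intermediate; intermediate -> target; intermediate -> side product; starting material + protic impurity -> quenched substrate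

2. The nearest simulated flask to green and grey is Wednesday's run, with the same coupling partner, protic impurity and temperature, 35 °C. Its starting material, 0.34 M, lies above green's 0.15 M and below grey's 0.50 M. Monday's run, at 20 °C, we set aside.

3. We carry the branch logarithm L, the base-ten logarithm of target over side product (the selectivity factor in powers of ten). Wednesday's summed readings give L = 0.320.

4. From Wednesday's first reading to its last, L rises by 0.0164. Two neighbouring readings differ by more, 0.0378, so we can read no drift.

5. In the proposed steps, target and side product both leave the intermediate by first-order steps, so the intermediate cancels from their rate ratio. At fixed temperature, L then carries neither charge nor time. Green and grey share Wednesday's temperature, so we expect both at a share of 67.6 %, with no gap to set against the margin of 2 percentage points.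

6. The forecast, from the same sums, says neither, with 67.6 % for green and 67.6 % for grey, since the ratio “depends on temperature but not on concentrations, time or conversion”.

7. The simulation gives neither, with 68.3 % for green and 68.3 % for grey.

    starting material + coupling partner ⇌ intermediate (K = 0.0360 L mol⁻¹, k = 0.0410 L mol⁻¹ s⁻¹, Ea = 71.0 kJ mol⁻¹, ΔH = −8.00 kJ mol⁻¹)
    intermediate → target (k = 0.0950 s⁻¹, Ea = 75.0 kJ mol⁻¹)
    intermediate → side product (k = 0.0440 s⁻¹, Ea = 73.0 kJ mol⁻¹)
    starting material + protic impurity → quenched substrate (k = 0.580 L mol⁻¹ s⁻¹, Ea = 41.0 kJ mol⁻¹)
    (constants at 35 °C)

Now take the neighbour of grey charged with 0.40 M of coupling partner. At 10.0 min it keeps 50.4 % of its starting material, more than grey's 14.9 %. Its side product stands at 15.0 %, and multiplying that by ten to the power L gives 31.3 % of target. The neighbour holds 32.4 % of target, a share of 68.3 %.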